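## Retrosynthetic overview

1. The ArC7–CH2–C7′ bond is made last, by intermolecular Michael addition of the vinylogous acid decarboxycitrinin to the ortho-quinone methide released from the 7-(aminomethyl) Mannich base of the isochroman-diol half.
2. The isochroman diol comes from decarboxycitrinin by hydride addition at C1; decarboxycitrinin comes from phenol A, (2R,3S)-3-(3,5-dihydroxy-2-methylphenyl)butan-2-ol, plus one orthoformate carbon.
3. Phenol A comes from an aryl Grignard reagent and (2S,3S)-2,3-epoxybutane (anti opening sets the benzylic centre), followed by Mitsunobu inversion of the carbinol centre.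
4. The aryl bromide comes from 1-bromo-3,5-dimethoxybenzene (formylation, deoxygenation, OMe to OBn swap); the epoxide comes from (2S,3S)-butane-2,3-diol.
5. Ring order: the benzene ring is bought; the pyran ring is closed once, on phenol A, and serves both halves; the union forms no ring.

Assumption: the quinone-methide half is written as the 8-oxo-6-hydroxy tautomer, as in the given SMILES; it equilibrates with the 6-oxo-8-hydroxy form and both denote the same compound.

## Route

Step 1
Reactants: 1 1-bromo-3,5-dimethoxybenzene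
Product: 3 2-bromo-4,6-dimethoxybenzaldehyde, via aryl iminium chloride 2 (not isolated)
Conditions: POCl3, DMF, 0 → 95 °C; then ice/H2O
Reagents that add atoms: N,N-dimethylformamide, CN(C)C=O; water, O
Why: Vilsmeier–Haack formylation, in which the chloroiminium ion attacks the ring carbon ortho to Br that is ortho/para to both OMe groups and the iminium salt 2 is hydrolysed to the aldehyde.

Step 2
Reactants: 3 2-bromo-4,6-dimethoxybenzaldehyde
Product: 4 1-bromo-3,5-dimethoxy-2-methylbenzene
Conditions: Et3SiH (2.5 equiv), TFA, CH2Cl2, 0 °C → rt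
Reagents that add atoms: none
Why: Ionic hydrogenation, in which the doubly OMe-stabilised benzylic cation takes hydride twice from the silane so that CHO becomes CH3 while the aryl bromide is untouched.

Step 3
Reactants: 4 1-bromo-3,5-dimethoxy-2-methylbenzene
Product: 6 5-bromo-4-methylbenzene-1,3-diol, via bis(dibromoboryl) ether 5 (not isolated)
Conditions: BBr3 (2.5 equiv), CH2Cl2, −78 °C → rt; then H2O
Reagents that add atoms: none
Why: Lewis-acid ether cleavage, in which BBr3 complexes each OMe, bromide removes the methyl group by SN2 and the aryl borate 5 is hydrolysed on work-up.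

Step 4
Reactants: 6 5-bromo-4-methylbenzene-1,3-diol
Product: 7 1,5-bis(benzyloxy)-3-bromo-2-methylbenzene
Conditions: BnBr (2.3 equiv), K2CO3 (3 equiv), DMF, rt → 50 °C
Reagents that add atoms: benzyl bromide, BrCc1ccccc1
Why: Williamson ether synthesis, giving phenol protection that survives Grignard and Mitsunobu chemistry and is later removed by neutral hydrogenolysis.

Step 5
Reactants: 8 (2S,3S)-butane-2,3-diol
Product: 9 (2S,3R)-3-bromobutan-2-yl acetate
Conditions: HBr (33% in AcOH), 0 °C → rt
Reagents that add atoms: acetic acid, CC(=O)O; hydrogen bromide, Br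
Why: Acetoxonium (1,3-dioxolan-2-ylium) formation with both C–O bonds intact, then SN2 opening by bromide with inversion at one of the two equivalent carbons, gives the erythro bromo acetate.

Step 6
Reactants: 9 (2S,3R)-3-bromobutan-2-yl acetate
Product: 11 (2S,3S)-2,3-dimethyloxirane, via bromohydrin 10 (not isolated)
Conditions: KOH (2.5 equiv), H2O/diethylene glycol, 0 → 70 °C, epoxide distilled off as formed (bp 54 °C), dried over CaH2
Reagents that add atoms: none
Why: Saponification to bromohydrin 10 and intramolecular Williamson closure invert the bromide-bearing carbon a second time, so net retention gives the trans (2S,3S)-epoxide.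

Step 7
Reactants: 7 1,5-bis(benzyloxy)-3-bromo-2-methylbenzene; 11 (2S,3S)-2,3-dimethyloxirane
Product: 13 (2S,3S)-3-[3,5-bis(benzyloxy)-2-methylphenyl]butan-2-ol, via aryl Grignard reagent 12 (not isolated)
Conditions: Mg, THF, reflux; then CuI (10 mol%), 11 (1.5 equiv), THF, −30 → 0 °C; then aq NH4Cl
Reagents that add atoms: none
Why: CuI-catalysed SN2 opening of the C2-symmetric trans-epoxide by the aryl Grignard reagent occurs anti to oxygen, so the benzylic centre is set (S) by inversion while the carbinol centre keeps the epoxide configuration (S).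

Step 8
Reactants: 13 (2S,3S)-3-[3,5-bis(benzyloxy)-2-methylphenyl]butan-2-ol
Product: 14 (2R,3S)-3-[3,5-bis(benzyloxy)-2-methylphenyl]butan-2-yl 4-nitrobenzoate
Conditions: 4-nitrobenzoic acid (2 equiv), PPh3 (2 equiv), DIAD (2 equiv), toluene, 0 °C → rt; recrystallise
Reagents that add atoms: 4-nitrobenzoic acid, OC(=O)c1ccc(cc1)[N+](=O)[O-]
Why: Mitsunobu reaction, in which the alkoxyphosphonium ion is displaced by 4-nitrobenzoate in an SN2 step that inverts C2 to R and so creates the threo relationship needed for trans-3,4-dimethyl groups.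

Step 9
Reactants: 14 (2R,3S)-3-[3,5-bis(benzyloxy)-2-methylphenyl]butan-2-yl 4-nitrobenzoate
Product: 15 (2R,3S)-3-[3,5-bis(benzyloxy)-2-methylphenyl]butan-2-ol
Conditions: K2CO3 (0.3 equiv), MeOH/THF, rt
Reagents that add atoms: none
Why: Base-catalysed transesterification cleaves the activated ester at the acyl carbon, so the C2 configuration is retained.

Step 10
Reactants: 15 (2R,3S)-3-[3,5-bis(benzyloxy)-2-methylphenyl]butan-2-ol
Product: 16 phenol A [(2R,3S)-3-(3,5-dihydroxy-2-methylphenyl)butan-2-ol]
Conditions: H2 (1 atm), Pd/C (10%), EtOAc/MeOH, rt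
Reagents that add atoms: none
Why: Catalytic hydrogenolysis removes both benzyl ethers under neutral conditions and nothing else in the molecule is reducible.

Step 11
Reactants: 16 phenol A
Product: 18 decarboxycitrinin [(3R,4S)-6-hydroxy-3,4,5-trimethyl-3,4-dihydro-8H-isochromen-8-one], via 1-ethoxyisochroman 17 (not isolated)
Conditions: HC(OEt)3 (1.5 equiv), TFA (5 equiv), CH2Cl2, 0 °C → rt; then 1 M aq HCl/THF, rt; adjust to pH 4–5
Reagents that add atoms: triethyl orthoformate, CCOC(OCC)OCC
Why: Orthoester exchange at the secondary OH gives a tethered dialkoxycarbenium ion that attacks the only ortho ring carbon (oxa-Pictet–Spengler-type intramolecular Friedel–Crafts formylation), and loss of EtOH from 17 gives the vinylogous-acid quinone methide with both stereocentres untouched.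

Step 12
Reactants: 18 decarboxycitrinin (about 45% of the batch)
Product: 19 (3R,4S)-3,4,5-trimethyl-3,4-dihydro-1H-isochromene-6,8-diol
Conditions: NaBH4 (1.5 equiv), MeOH, 0 °C → rt, argon; then aq NH4Cl
Reagents that add atoms: none
Why: Conjugate (1,6) hydride addition at C1 of the quinone methide is driven by aromatisation and leaves C3 and C4 unchanged.

Step 13
Reactants: 19 (3R,4S)-3,4,5-trimethyl-3,4-dihydro-1H-isochromene-6,8-diol
Product: 20 (3R,4S)-7-[(dimethylamino)methyl]-3,4,5-trimethyl-3,4-dihydro-1H-isochromene-6,8-diol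
Conditions: CH2=NMe2+ I− (1.05 equiv), CH2Cl2, 0 °C → rt, argon; then aq NaHCO3
Reagents that add atoms: N,N-dimethylmethylideneammonium iodide (Eschenmoser's salt), C=[N+](C)C.[I-]
Why: Mannich reaction of the preformed iminium ion at C7, the only free ring carbon, which is activated by two ortho OH groups.

Step 14
Reactants: 20 (3R,4S)-7-[(dimethylamino)methyl]-3,4,5-trimethyl-3,4-dihydro-1H-isochromene-6,8-diol
Product: 21 1-[(3R,4S)-6,8-dihydroxy-3,4,5-trimethyl-3,4-dihydro-1H-isochromen-7-yl]-N,N,N-trimethylmethanaminium iodide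
Conditions: MeI (5 equiv), THF/Et2O, rt, dark; salt filtered off
Reagents that add atoms: iodomethane, CI
Why: Menshutkin N-alkylation turns the amine into a leaving group that departs at room temperature, and without added base the phenols are not methylated.

Step 15
Reactants: 21 the trimethylammonium iodide; 18 decarboxycitrinin (1.3 equiv)
Product: 23 (3R,4S)-7-{[(3R,4S)-6,8-dihydroxy-3,4,5-trimethyl-3,4-dihydro-1H-isochromen-7-yl]methyl}-6-hydroxy-3,4,5-trimethyl-3,4-dihydro-8H-isochromen-8-one (the target), via ortho-quinone methide 22 (not isolated)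
Conditions: K2CO3 (2 equiv), DMF, 0 °C → rt, argon; then pH 4 buffer
Reagents that add atoms: none
Why: Base-induced loss of NMe3 gives ortho-quinone methide 22, and the enolate of vinylogous acid 18 adds through C7 to its exocyclic methylene in an intermolecular Michael addition that rearomatises the isochroman ring and touches no stereocentre.

## Compound list

1 | 1-bromo-3,5-dimethoxybenzene | COc1cc(Br)cc(OC)c1 | starting material
2 | N-[(2-bromo-4,6-dimethoxyphenyl)methylidene]-N-methylmethanaminium chloride | COc1cc(OC)c(C=[N+](C)C)c(Br)c1.[Cl-] | intermediate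
3 | 2-bromo-4,6-dimethoxybenzaldehyde | COc1cc(OC)c(C=O)c(Br)c1 | intermediate
4 | 1-bromo-3,5-dimethoxy-2-methylbenzene | COc1cc(OC)c(C)c(Br)c1 | intermediate
5 | 1-bromo-3,5-bis[(dibromoboranyl)oxy]-2-methylbenzene | Cc1c(Br)cc(OB(Br)Br)cc1OB(Br)Br | intermediate
6 | 5-bromo-4-methylbenzene-1,3-diol | Cc1c(O)cc(O)cc1Br | intermediate
7 | 1,5-bis(benzyloxy)-3-bromo-2-methylbenzene | Cc1c(Br)cc(OCc2ccccc2)cc1OCc1ccccc1 | intermediate
8 | (2S,3S)-butane-2,3-diol | C[C@H](O)[C@H](C)O | starting material
9 | (2S,3R)-3-bromobutan-2-yl acetate | C[C@H](OC(C)=O)[C@@H](C)Br | intermediate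
10 | (2S,3R)-3-bromobutan-2-ol | C[C@H](O)[C@@H](C)Br | intermediate
11 | (2S,3S)-2,3-dimethyloxirane (trans-2,3-epoxybutane) | C[C@@H]1O[C@H]1C | intermediate
12 | [3,5-bis(benzyloxy)-2-methylphenyl]magnesium bromide | Cc1c([Mg]Br)cc(OCc2ccccc2)cc1OCc1ccccc1 | intermediate
13 | (2S,3S)-3-[3,5-bis(benzyloxy)-2-methylphenyl]butan-2-ol | C[C@H](O)[C@@H](C)c1cc(OCc2ccccc2)cc(OCc2ccccc2)c1C | intermediate
14 | (2R,3S)-3-[3,5-bis(benzyloxy)-2-methylphenyl]butan-2-yl 4-nitrobenzoate | C[C@@H](OC(=O)c1ccc(cc1)[N+](=O)[O-])[C@@H](C)c1cc(OCc2ccccc2)cc(OCc2ccccc2)c1C | intermediate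
15 | (2R,3S)-3-[3,5-bis(benzyloxy)-2-methylphenyl]butan-2-ol | C[C@@H](O)[C@@H](C)c1cc(OCc2ccccc2)cc(OCc2ccccc2)c1C | intermediate
16 | phenol A, (2R,3S)-3-(3,5-dihydroxy-2-methylphenyl)butan-2-ol | C[C@@H](O)[C@@H](C)c1cc(O)cc(O)c1C | intermediate
17 | (3R,4S)-1-ethoxy-3,4,5-trimethyl-3,4-dihydro-1H-isochromene-6,8-diol (both C1 epimers) | c1c(O)c(C)c2c(c1O)C(OCC)O[C@H](C)[C@H]2C | intermediate
18 | decarboxycitrinin, (3R,4S)-6-hydroxy-3,4,5-trimethyl-3,4-dihydro-8H-isochromen-8-one | CC1=C2C(=CO[C@H](C)[C@H]2C)C(=O)C=C1O | intermediate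
19 | (3R,4S)-3,4,5-trimethyl-3,4-dihydro-1H-isochromene-6,8-diol | c1c(O)c(C)c2c(c1O)CO[C@H](C)[C@H]2C | intermediate
20 | (3R,4S)-7-[(dimethylamino)methyl]-3,4,5-trimethyl-3,4-dihydro-1H-isochromene-6,8-diol | CN(C)Cc1c(O)c(C)c2c(c1O)CO[C@H](C)[C@H]2C | intermediate
21 | 1-[(3R,4S)-6,8-dihydroxy-3,4,5-trimethyl-3,4-dihydro-1H-isochromen-7-yl]-N,N,N-trimethylmethanaminium iodide | C[N+](C)(C)Cc1c(O)c(C)c2c(c1O)CO[C@H](C)[C@H]2C.[I-] | intermediate
22 | (3R,4S)-8-hydroxy-3,4,5-trimethyl-7-methylidene-3,4-dihydro-1H-isochromen-6(7H)-one (ortho-quinone methide) | C=C1C(=O)C(C)=C2C(CO[C@H](C)[C@H]2C)=C1O | intermediate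
23 | dicitrinone I, (3R,4S)-7-{[(3R,4S)-6,8-dihydroxy-3,4,5-trimethyl-3,4-dihydro-1H-isochromen-7-yl]methyl}-6-hydroxy-3,4,5-trimethyl-3,4-dihydro-8H-isochromen-8-one | CC1=C2C(=CO[C@H](C)[C@H]2C)C(=O)C(Cc2c(O)c(C)c3c(c2O)CO[C@H](C)[C@H]3C)=C1O | target

## Summary

Total step count: 15.
Longest linear sequence: 13 steps (1 → 23 through steps 1–4 and 7–15; the epoxide branch, steps 5–6, joins at step 7).

Three steps most likely to fail:

Step 8 (Mitsunobu inversion). The alcohol is hindered, and elimination to the styrene or retention through aryl participation could lower yield or stereochemical purity. Fallback: set out from 13 and oxidise it with Dess–Martin periodinane (CH2Cl2, NaHCO3, 0 °C → rt) to the ketone (3S)-3-[3,5-bis(benzyloxy)-2-methylphenyl]butan-2-one F1. Reduce F1 with LiBH(s-Bu)3 in THF at −78 °C; Felkin–Anh delivery of hydride anti to the aryl group gives the threo (2R,3S) alcohol. The path comes back to the route at 15 and bypasses 14.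

Step 11 (orthoformate annulation). Intermolecular formylation at the carbon between the two OH groups, or attack of unreacted 16 on the electrophilic C1 of 18, could compete. Fallback: set out from 15 and protect the alcohol with MOMCl/iPr2NEt (CH2Cl2) to give the MOM ether 1,5-bis(benzyloxy)-3-[(2S,3R)-3-(methoxymethoxy)butan-2-yl]-2-methylbenzene F2. TMSOTf (CH2Cl2, −40 → 0 °C) ionises F2 to an oxocarbenium ion that can only close onto the ortho ring carbon, giving (3R,4S)-6,8-bis(benzyloxy)-3,4,5-trimethyl-3,4-dihydro-1H-isochromene F3. Hydrogenolysis (H2, Pd/C, EtOAc) of F3 gives 19 directly. About half of 19 is then dehydrogenated at C1 with DDQ (1 equiv, dioxane, rt), where the path comes back to the route at 18.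

Step 15 (quinone-methide Michael union). Compound 22 could dimerise or be captured at oxygen faster than C7 of 18 adds. Fallback with the roles of donor and acceptor exchanged: set out from 18 and treat it with Eschenmoser's salt (CH2Cl2, 0 °C) to aminomethylate its C7, giving (3R,4S)-7-[(dimethylamino)methyl]-6-hydroxy-3,4,5-trimethyl-3,4-dihydro-8H-isochromen-8-one F4. Warming F4 with 19 in AcOH/NaOAc at 50–60 °C expels dimethylamine to give the enedione (3R,4S)-3,4,5-trimethyl-7-methylidene-3,4-dihydro-6H-isochromene-6,8(7H)-dione F5. The free C7 of resorcinol 19 adds to F5 in a Michael (Friedel–Crafts-type) addition, and the path comes back to the route at 23.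

## Further compounds

F1 | step 8 | (3S)-3-[3,5-bis(benzyloxy)-2-methylphenyl]butan-2-one | CC(=O)[C@@H](C)c1cc(OCc2ccccc2)cc(OCc2ccccc2)c1C
F2 | step 11 | 1,5-bis(benzyloxy)-3-[(2S,3R)-3-(methoxymethoxy)butan-2-yl]-2-methylbenzene | C[C@@H](OCOC)[C@@H](C)c1cc(OCc2ccccc2)cc(OCc2ccccc2)c1C
F3 | step 11 | (3R,4S)-6,8-bis(benzyloxy)-3,4,5-trimethyl-3,4-dihydro-1H-isochromene | c1c(OCc3ccccc3)c(C)c2c(c1OCc4ccccc4)CO[C@H](C)[C@H]2C
F4 | step 15 | (3R,4S)-7-[(dimethylamino)methyl]-6-hydroxy-3,4,5-trimethyl-3,4-dihydro-8H-isochromen-8-one | CC1=C2C(=CO[C@H](C)[C@H]2C)C(=O)C(CN(C)C)=C1O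
F5 | step 15 | (3R,4S)-3,4,5-trimethyl-7-methylidene-3,4-dihydro-6H-isochromene-6,8(7H)-dione | CC1=C2C(=CO[C@H](C)[C@H]2C)C(=O)C(=C)C1=O
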